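## Retrosynthetic overview

Ring atoms are O1 and C2–C5, the exocyclic carbon is C6, and the carbinol carbon is C1'.

1. C5=CBr2 comes from E1cB loss of HBr from a 5-(tribromomethyl)butenolide, so C5 and C6 arrive ready-made in bromal.
2. The butenolide is the only ring and is closed last. The C4–C5 bond joins a β-acylvinyl anion (an unsaturated homoenolate, held as an α-bromoalkenyl magnesium carbenoid cis to the ester) to the bromal carbonyl. Both carbons are natural electrophiles. The alkoxide then lactonises onto the ester.
3. The carbenoid comes from Br/Mg exchange on a β,β-dibromoacrylate, which comes from Ramirez olefination of an α-keto ester.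
4. The α-keto ester comes from oxidation of an α-diazo ester. That ester comes from a catalytic asymmetric aldol of ethyl diazoacetate with butanal, which sets the only stereocentre as (R). The acetate is put on in the same pot and carried to the end.

The magnesium-catalysed aldol is written for the ligand enantiomer that gives (R)-3; both antipodes are sold, and the configuration is checked on compound 4 before going on.

## Route

Step 1
Reactants: 1 butanal; 2 ethyl diazoacetate
Product: 4 ethyl (3R)-3-acetoxy-2-diazohexanoate, via diazo alcohol 3 (not isolated)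
Conditions: Bu2Mg (10 mol%), 2,6-bis{[2-(hydroxydiphenylmethyl)pyrrolidin-1-yl]methyl}-4-methylphenol (ProPhenol ligand, 5 mol%, the antipode that furnishes (R)-3), cis-cyclopentane-1,2-diol (5 mol%), THF, −20 °C, 24–48 h; then Ac2O, Et3N, 4-(dimethylamino)pyridine (5 mol%), 0 °C
Reagents that add atoms: acetic anhydride, CC(=O)OC(C)=O
Why: In this direct catalytic asymmetric aldol addition of a diazo ester, the dinuclear magnesium–ligand complex holds deprotonated 2 and aldehyde 1 side by side and delivers the diazo carbon to the Si face of 1, which sets C1' as (R), and the in-pot O-acetylation breaks no bond at that centre.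

Step 2
Reactants: 4 ethyl (3R)-3-acetoxy-2-diazohexanoate
Product: 5 ethyl (3R)-3-acetoxy-2-oxohexanoate
Conditions: dimethyldioxirane (about 0.07 M in acetone, 1.2 equiv), 0 °C, 15 min; dry by toluene azeotrope
Reagents that add atoms: dimethyldioxirane, CC1(C)OO1
Why: In this diazo-to-carbonyl oxidation the dioxirane transfers an oxygen atom to the nucleophilic diazo carbon with loss of N2 under neutral conditions, so the acetate, the ester and the now enolisable stereocentre are untouched.

Step 3
Reactants: 5 ethyl (3R)-3-acetoxy-2-oxohexanoate
Product: 6 ethyl (3R)-3-acetoxy-2-(dibromomethylidene)hexanoate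
Conditions: CBr4 (2 equiv), PPh3 (4 equiv), CH2Cl2, 0 °C, 1 h
Reagents that add atoms: carbon tetrabromide, BrC(Br)(Br)Br
Why: In this Ramirez dibromo-olefination (Wittig type, the first stage of the Corey–Fuchs sequence) the weakly basic ylide Ph3P=CBr2 attacks only the very electrophilic keto carbonyl of the α-keto ester, so both esters survive and the neighbouring stereocentre is not enolised at 0 °C.

Step 4
Reactants: 6 ethyl (3R)-3-acetoxy-2-(dibromomethylidene)hexanoate; 7 tribromoacetaldehyde (bromal)
Product: 11 (1R)-1-[4-bromo-5-(dibromomethylidene)-2-oxo-2,5-dihydrofuran-3-yl]butyl acetate (target), via magnesium carbenoid 8 (not isolated), via magnesium alkoxide 9 (not isolated), via tribromomethyl butenolide 10 (not isolated)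
Conditions: iPrMgCl (1.05 equiv), THF, −78 °C, 20 min; cannulate into freshly distilled 7 (1.5 equiv), THF, −78 → 0 °C; Et3N (1.5 equiv), 0 °C, 30 min; aq NH4Cl
Reagents that add atoms: none
Why: Proposed new method: Br/Mg exchange takes only the bromine cis to CO2Et (ester chelation, and the other bromine is shielded by the branched arm) to give the α-bromoalkenyl Grignard 8, a β-acylvinyl anion whose normally electrophilic β-carbon adds to the very electrophilic, non-enolisable carbonyl of 7, after which alkoxide 9 lactonises on the cis ester and removal of the acidic C5–H of 10 expels bromide from the CBr3 group (E1cB, much faster than loss of the poorer acetate leaving group), with C1' a spectator and the transient C5 centre erased; the closest known reaction type is halogen–magnesium exchange of β,β-dibromo- or (Z)-β-iodoacrylates followed by aldehyde trapping to butenolides, and the new elements are bromal as partner (risk: attack at bromine) and the terminating dehydrobromination.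

## Compound list

1 | butanal | CCCC=O | starting material
2 | ethyl diazoacetate | CCOC(=O)C=[N+]=[N-] | starting material
3 | ethyl (3R)-2-diazo-3-hydroxyhexanoate | CCC[C@@H](O)C(=[N+]=[N-])C(=O)OCC | intermediate (not isolated)
4 | ethyl (3R)-3-acetoxy-2-diazohexanoate | CCC[C@@H](OC(C)=O)C(=[N+]=[N-])C(=O)OCC | intermediate
5 | ethyl (3R)-3-acetoxy-2-oxohexanoate | CCC[C@@H](OC(C)=O)C(=O)C(=O)OCC | intermediate
6 | ethyl (3R)-3-acetoxy-2-(dibromomethylidene)hexanoate | CCC[C@@H](OC(C)=O)C(=C(Br)Br)C(=O)OCC | intermediate
7 | tribromoacetaldehyde (bromal) | O=CC(Br)(Br)Br | starting material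
8 | ethyl (2E,3R)-3-acetoxy-2-[bromo(chloromagnesio)methylidene]hexanoate (MgCl cis to CO2Et, Br cis to the acetoxybutyl arm) | CCC[C@@H](OC(C)=O)/C(C(=O)OCC)=C(\Br)[Mg]Cl | intermediate (not isolated)
9 | chloromagnesium alkoxide of ethyl (2E,3R)-3-acetoxy-2-(1,3,3,3-tetrabromo-2-hydroxypropylidene)hexanoate (both carbinol epimers, carbinol carbon cis to CO2Et) | CCC[C@@H](OC(C)=O)/C(C(=O)OCC)=C(\Br)C(O[Mg]Cl)C(Br)(Br)Br | intermediate (not isolated)
10 | (1R)-1-[4-bromo-2-oxo-5-(tribromomethyl)-2,5-dihydrofuran-3-yl]butyl acetate (both C5 epimers) | CCC[C@@H](OC(C)=O)C1=C(Br)C(C(Br)(Br)Br)OC1=O | intermediate (not isolated)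
11 | (1R)-1-[4-bromo-5-(dibromomethylidene)-2-oxo-2,5-dihydrofuran-3-yl]butyl acetate | CCC[C@@H](OC(C)=O)C1=C(Br)C(=C(Br)Br)OC1=O | target

## Count and risks

Total step count: 4. Longest linear sequence: 4.

**Step 4 is the riskiest.** Carbenoid 8 may attack a bromine of 7 instead of its carbonyl, which only returns 6. The weakly nucleophilic alkoxide 9 may also close slowly. The fallback sets out from 6 and comes back at 10. It brings the polybrominated carbon in as a nucleophile instead of an electrophile. Carbenoid 8 is made as before but quenched with DMF, giving the aldehyde ethyl (2E,3R)-3-acetoxy-2-(1-bromo-2-oxoethylidene)hexanoate F1. Tribromomethyl anion, released by decarboxylation of sodium tribromoacetate (Br3CCO2Na) in DMF at 0 °C to room temperature, adds to that aldehyde. This gives ethyl (2E,3R)-3-acetoxy-2-(1,3,3,3-tetrabromo-2-hydroxypropylidene)hexanoate F2. F2 closes to 10 on its own or with catalytic p-toluenesulfonic acid in toluene. Et3N then takes 10 to 11 as in the route.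

**Step 1 is next.** An unbranched, enolisable aldehyde may give a lower ee than the single-enantiomer goal needs. The fallback sets out from 1 and 2 and comes back at 4. It replaces asymmetric catalysis by resolution. A DBU-catalysed aldol in MeCN gives racemic ethyl 2-diazo-3-hydroxyhexanoate F3. Immobilised Candida antarctica lipase B with vinyl acetate in MTBE at 30 °C then acetylates the (R)-alcohol preferentially, because the large diazo ester arm sits against the medium propyl arm (Kazlauskas rule). This gives 4 directly and leaves ethyl (3S)-2-diazo-3-hydroxyhexanoate F4, which is removed by chromatography.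

**Step 3 is third.** The keto group carries a branched neighbour, and 5 can hydrate or enolise, so conversion or ee may suffer. The fallback sets out from 5 and comes back at 6. It replaces the phosphorus ylide by a copper-catalysed olefination of a hydrazone. One equivalent of hydrazine hydrate in EtOH at 0 °C gives ethyl (3R)-3-acetoxy-2-hydrazinylidenehexanoate F5, whose α-proton is much less acidic than that of 5. CBr4 (3 equiv), CuCl (10 mol%) and Et3N in DMSO at room temperature then convert C=N–NH2 into C=CBr2 with loss of N2, giving 6.

## Further compounds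

F1 | step 4 | ethyl (2E,3R)-3-acetoxy-2-(1-bromo-2-oxoethylidene)hexanoate | CCC[C@@H](OC(C)=O)/C(C(=O)OCC)=C(\Br)C=O
F2 | step 4 | ethyl (2E,3R)-3-acetoxy-2-(1,3,3,3-tetrabromo-2-hydroxypropylidene)hexanoate (both carbinol epimers) | CCC[C@@H](OC(C)=O)/C(C(=O)OCC)=C(\Br)C(O)C(Br)(Br)Br
F3 | step 1 | racemic ethyl 2-diazo-3-hydroxyhexanoate | CCCC(O)C(=[N+]=[N-])C(=O)OCC
F4 | step 1 | ethyl (3S)-2-diazo-3-hydroxyhexanoate | CCC[C@H](O)C(=[N+]=[N-])C(=O)OCC
F5 | step 3 | ethyl (3R)-3-acetoxy-2-hydrazinylidenehexanoate | CCC[C@@H](OC(C)=O)C(=NN)C(=O)OCC
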